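The route rests on reading ring C of unit 2 (O1''–C2''–C3''–C4''–C4a''–C8a''), without its fused arene, as a cis-2-aryl-2,3-dihydropyran-4-one, the endo hetero-Diels–Alder adduct of an aryl aldehyde. One Eu(hfc)3-catalysed cycloaddition forms C2''–C3'' and O1''–C8a'', closes that ring and sets C2'' and C3''; the feature exploited is the cis C2''-H/C3''-H pair. The precursor is the (2S,3R)-trans-flavanone of unit 1 carrying on C3 a (1E,3Z)-1-methoxy-3-silyloxybutadienyl arm, partnered with 4-(benzyloxy)benzaldehyde. Ring A of unit 2 is annulated afterwards on C4a''=C8a''; benzyl ethers allow a neutral final deprotection.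

Key step: step 10

Numbering: unit 1 is the 4-methoxyphenyl flavanone (plain locants); unit 2 is the 4-hydroxyphenyl flavanone (double-primed locants, used from the dihydropyranone stage on, where C4a'' and C8a'' are the two alkene carbons).

Assumption: the (S)-configured bisphosphine in step 3 is taken to give the 2S flavanone, by analogy with rhodium-catalysed aryl transfer to cyclic enones; the mirror-image ligand is used if a pilot run shows the opposite sense.

Design remarks: benzyl ethers replace acid-labile acetals so that the epimerisable cis C2''/C3'' pair never meets strong acid or base at the end. After C2 is set, the arm is built without strong base, because a free flavanone enolate can open ring C of unit 1 and racemise C2.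

Step 1
Reactants: 1 1-(2,4,6-trihydroxyphenyl)ethan-1-one
Product: 2 1-[2,4-bis(benzyloxy)-6-hydroxyphenyl]ethan-1-one
Conditions: BnBr (2.05 equiv), K2CO3, DMF, 0 → 25 °C
Reagents that add atoms: benzyl bromide, BrCc1ccccc1
Why: Williamson etherification takes the para hydroxyl and one ortho hydroxyl, while the remaining ortho hydroxyl, hydrogen-bonded to the acetyl carbonyl, resists alkylation.

Step 2
Reactants: 2 1-[2,4-bis(benzyloxy)-6-hydroxyphenyl]ethan-1-one
Product: 4 5,7-bis(benzyloxy)-4H-chromen-4-one, via enaminone 3 (not isolated)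
Conditions: Me2NCH(OMe)2, toluene, 90 °C; then conc. HCl, CH2Cl2, 25 °C
Reagents that add atoms: N,N-dimethylformamide dimethyl acetal, COC(OC)N(C)C
Why: Amide acetal condensation at the acetyl methyl gives the enaminone, and acid then drives 6-endo addition of the phenol to the β-carbon with loss of dimethylamine (enaminone route to chromones).

Step 3
Reactants: 4 5,7-bis(benzyloxy)-4H-chromen-4-one; 5 (4-methoxyphenyl)boronic acid
Product: 6 (2S)-5,7-bis(benzyloxy)-2-(4-methoxyphenyl)chroman-4-one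
Conditions: 5 (2 equiv), [Rh(OH)(cod)]2 (1.5 mol%), (S)-6,6'-dimethoxy-2,2'-bis[bis(3,4,5-trifluorophenyl)phosphino]biphenyl (3.3 mol%), toluene/H2O, 30 °C
Reagents that add atoms: none
Why: Rhodium-catalysed asymmetric conjugate arylation (Hayashi–Miyaura reaction) of the chromone, in which the aryl-rhodium species bound to the chiral bisphosphine selects one enone face and so sets C2 as S, the base-free medium protecting the product from ring opening.

Step 4
Reactants: 6 (2S)-5,7-bis(benzyloxy)-2-(4-methoxyphenyl)chroman-4-one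
Product: 7 (2S)-5,7-bis(benzyloxy)-2-(4-methoxyphenyl)-4-(trimethylsilyloxy)-2H-chromene
Conditions: Me3SiOTf, Et3N, CH2Cl2, 0 °C
Reagents that add atoms: trimethylsilyl trifluoromethanesulfonate, C[Si](C)(C)OS(=O)(=O)C(F)(F)F
Why: Soft enolisation (O-silylation, then amine deprotonation at C3) gives the enol silane without a free enolate, so the C2–O1 bond and the C2 configuration are not put at risk.

Step 5
Reactants: 7 enol silane of the (2S)-flavanone; 8 allyl methyl carbonate
Product: 9 (2S,3R)-3-allyl-5,7-bis(benzyloxy)-2-(4-methoxyphenyl)chroman-4-one (2,3-trans)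
Conditions: 8 (1.3 equiv), Pd2(dba)3 (2.5 mol%), dppe (6 mol%), Bu4N[Ph3SiF2] (10 mol%), THF, 25 °C
Reagents that add atoms: none
Why: Tsuji–Trost allylation of an enol silane, in which the π-allylpalladium methoxide formed by decarboxylation desilylates 7 and the palladium-associated enolate is allylated at C3 on the face opposite the C2 aryl group, giving the 2,3-trans (3R) isomer, which is also the thermodynamic one.

Step 6
Reactants: 9 (2S,3R)-3-allyl flavanone
Product: 10 (2S,3R)-5,7-bis(benzyloxy)-2-(4-methoxyphenyl)-3-(2-oxopropyl)chroman-4-one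
Conditions: PdCl2 (10 mol%), CuCl (30 mol%), O2 (1 atm), DMF/H2O, 25 °C
Reagents that add atoms: water, O
Why: Wacker oxidation with Markovnikov hydroxypalladation of the terminal alkene gives the methyl ketone, the standard conversion of a 2-allyl ketone into a 1,4-diketone.

Step 7
Reactants: 10 (2S,3R)-3-(2-oxopropyl) flavanone
Product: 11 (2S,3R)-5,7-bis(benzyloxy)-3-[(3E)-4-(dimethylamino)-2-oxobut-3-en-1-yl]-2-(4-methoxyphenyl)chroman-4-one
Conditions: Me2NCH(OMe)2 (4 equiv), toluene, 75 °C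
Reagents that add atoms: N,N-dimethylformamide dimethyl acetal, COC(OC)N(C)C
Why: Amide acetal condensation takes place at the unhindered methyl group (the arm CH2 is neopentyl-like and C3-H cannot give an enaminone), giving the E enaminone.

Step 8
Reactants: 11 (2S,3R)-enaminone
Product: 13 (2S,3R)-5,7-bis(benzyloxy)-3-[(3E)-4-methoxy-2-oxobut-3-en-1-yl]-2-(4-methoxyphenyl)chroman-4-one, via hydroxymethylene ketone 12 (not isolated)
Conditions: 1 M HCl, THF, 0 → 25 °C; then Me3SiCHN2, MeOH/toluene, 0 °C; then PPTS (cat.), CH2Cl2, 25 °C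
Reagents that add atoms: water, O; trimethylsilyldiazomethane, C[Si](C)(C)C=[N+]=[N-]
Why: Acid hydrolysis of the vinylogous amide gives the enolised β-keto aldehyde, whose acidic enol is O-methylated by the diazoalkane to the β-methoxy enone, a trace of acid then equilibrating the geometry to E.

Step 9
Reactants: 13 (2S,3R)-β-methoxy enone
Product: 14 (2S,3R)-5,7-bis(benzyloxy)-3-[(1Z,3E)-2-(tert-butyldimethylsilyloxy)-4-methoxybuta-1,3-dien-1-yl]-2-(4-methoxyphenyl)chroman-4-one (read from its methoxy end the arm is a (1E,3Z)-1-methoxy-3-silyloxy diene)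
Conditions: tBuMe2SiOTf (1.15 equiv), Et3N, Et2O, −40 → 0 °C
Reagents that add atoms: tert-butyldimethylsilyl trifluoromethanesulfonate, CC(C)(C)[Si](C)(C)OS(=O)(=O)C(F)(F)F
Why: Silyl triflate/amine enolisation of the vinylogous ester at its only enolisable CH2 gives the dienol silane with Z geometry (flavanone C3 cis to the silyloxy group, the usual outcome of amine-mediated silylation), the hindered tertiary C3-H next to the deactivated C4 ketone reacting more slowly.

Step 10
Reactants: 14 (2S,3R)-flavanone with the (1E,3Z)-1-methoxy-3-silyloxybutadienyl arm on C3; 15 4-(benzyloxy)benzaldehyde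
Product: 17 (2S,3R)-5,7-bis(benzyloxy)-3-[(2S,3S)-2-[4-(benzyloxy)phenyl]-4-oxo-3,4-dihydro-2H-pyran-3-yl]-2-(4-methoxyphenyl)chroman-4-one, via silyl enol ether cycloadduct 16 (not isolated)
Conditions: 15 (2 equiv), Eu(hfc)3 (10 mol%), CH2Cl2, 25 °C; then CF3CO2H (cat.), CH2Cl2, 0 °C
Reagents that add atoms: none
Why: The trivalent europium chelate activates 15 only mildly, so the aldehyde C=O and the s-cis diene combine in a concerted, asynchronous [4+2] cycloaddition that forms C2''–C3'' and O1''–C8a'' together, after which acid removes the silyl group and methanol to reveal the enone. The closest known reaction is the lanthanide-catalysed endo-selective cyclocondensation of aldehydes with 4-substituted 1-methoxy-3-silyloxy dienes, which gives cis-2,3-disubstituted dihydropyranones. Ring C of unit 2 is closed by this cycloaddition, a pericyclic six-membered ring closure in which the carbonyl group is the two-atom partner. C2'' is set relative to C3'' by the endo transition state, in which the aryl group of the europium-bound aldehyde lies under the diene while the flavanone sits outward on the Z enol silane terminus, so that the two end up cis (2''S,3''S). C3'' is set by the diene face, which C3 controls: with C3-H eclipsing the enol silane double bond to relieve allylic strain, the C2 side carrying the anisyl group shields one face and the aldehyde adds on the face flanked by the C4 carbonyl, the chiral europium ligand (antipode chosen to match) adding a smaller bias. The step needs endo over exo addition and one diene face; the first is secured by staying in the pericyclic regime (no strong Lewis acids such as BF3·OEt2 or TiCl4, which open a stepwise aldol path to the trans isomer), the second by the C3 stereocentre.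

Step 11
Reactants: 17 cis-dihydropyranone joined to the trans-flavanone
Product: 19 (2S,3R)-5,7-bis(benzyloxy)-3-[(2S,3S)-2-[4-(benzyloxy)phenyl]-4-oxo-5-(phenylsulfanyl)-3,4-dihydro-2H-pyran-3-yl]-2-(4-methoxyphenyl)chroman-4-one, via chloro sulfide adduct 18 (not isolated)
Conditions: PhSH, N-chlorosuccinimide, CH2Cl2, 0 °C; then 17, −78 °C; then Et3N, −78 → 0 °C
Reagents that add atoms: benzenesulfenyl chloride, ClSc1ccccc1 (made in the flask from benzenethiol, Sc1ccccc1, and N-chlorosuccinimide)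
Why: Electrophilic sulfenylation of an enol ether, in which the sulfenyl chloride adds across C4a''=C8a'' (sulfur on the nucleophilic C4a'', chloride on the acetal carbon) far faster at −78 °C than it attacks the acylated trialkoxyarene, and amine-assisted loss of HCl restores the vinylogous ester.

Step 12
Reactants: 19 5-(phenylsulfanyl) dihydropyranone
Product: 20 (2S,3R)-5,7-bis(benzyloxy)-3-[(2S,3S)-2-[4-(benzyloxy)phenyl]-4-oxo-5-(phenylsulfinyl)-3,4-dihydro-2H-pyran-3-yl]-2-(4-methoxyphenyl)chroman-4-one (both sulfur epimers)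
Conditions: mCPBA (1.0 equiv), NaHCO3, CH2Cl2, −78 → −40 °C
Reagents that add atoms: 3-chloroperoxybenzoic acid, OOC(=O)c1cccc(Cl)c1
Why: Sulfide-to-sulfoxide oxidation with one equivalent of peracid at low temperature is faster than Baeyer–Villiger or arene oxidation, and the sulfur epimers need not be separated.

Step 13
Reactants: 21 methyl 3-(trimethylsilyloxy)but-2-enoate
Product: 22 1-methoxy-1,3-bis(trimethylsilyloxy)buta-1,3-diene
Conditions: LiN(iPr)2, THF, −78 °C; then Me3SiCl, −78 → 0 °C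
Reagents that add atoms: chlorotrimethylsilane, C[Si](C)(C)Cl
Why: γ-Deprotonation of the β-silyloxy enoate gives a dienolate that is silylated on oxygen, the standard preparation of 1,3-bis(silyloxy) dienes.

Step 14
Reactants: 20 5-(phenylsulfinyl) dihydropyranone; 22 1-methoxy-1,3-bis(trimethylsilyloxy)buta-1,3-diene
Product: 25 (2S,3R)-5,7-bis(benzyloxy)-3-[(2S,3S)-2-[4-(benzyloxy)phenyl]-5,7-dihydroxy-4-oxochroman-3-yl]-2-(4-methoxyphenyl)chroman-4-one, via sulfinyl cycloadduct 23 (not isolated), via dienyl ketal 24 (not isolated)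
Conditions: 22 (3 equiv), toluene, 25 → 80 °C; then 0.1 M HCl, THF, 0 °C
Reagents that add atoms: none
Why: Proposed new method: the sulfinyl and carbonyl groups lower the LUMO of C4a''=C8a'' so that the electron-rich trioxygenated diene adds in a normal-demand [4+2] sense with its CH2 terminus on C8a'' and its ketene acetal carbon on C4a'', the sulfoxide then leaves by thermal syn elimination with the cis C8a''-H while C7'' is still masked as its enol silane (so O1'' has no carbonyl to be expelled from), and brief dilute-acid hydrolysis of the silyl ketal with loss of methanol lets the new ring tautomerise to the 5'',7''-dihydroxyarene without touching C2'' or C3''; the closest known reaction type is the cycloaddition, sulfenic acid elimination and aromatisation of 2-sulfinyl enones and sulfinylquinones with 1-oxygenated 3-silyloxy dienes, not yet shown on a 5-sulfinyl dihydropyran-4-one, whose ring oxygen makes the alkene a weaker dienophile.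

Step 15
Reactants: 25 tri-O-benzyl biflavanone
Product: 26 (2S,3R)-5,7-dihydroxy-3-[(2S,3S)-5,7-dihydroxy-2-(4-hydroxyphenyl)-4-oxochroman-3-yl]-2-(4-methoxyphenyl)chroman-4-one (CNP0196568.6)
Conditions: H2 (1 atm), Pd/C (10 wt%), EtOAc/MeOH, 25 °C
Reagents that add atoms: none
Why: Hydrogenolysis of the three aryl benzyl ethers under neutral conditions should leave the acid- and base-epimerisable cis C2''/C3'' pair and both benzylic C2–O bonds intact.

Compound list
1 | 1-(2,4,6-trihydroxyphenyl)ethan-1-one | CC(=O)c1c(O)cc(O)cc1O | starting material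
2 | 1-[2,4-bis(benzyloxy)-6-hydroxyphenyl]ethan-1-one | CC(=O)c1c(O)cc(OCc2ccccc2)cc1OCc1ccccc1 | intermediate
3 | (2E)-1-[2,4-bis(benzyloxy)-6-hydroxyphenyl]-3-(dimethylamino)prop-2-en-1-one | CN(C)/C=C/C(=O)c1c(O)cc(OCc2ccccc2)cc1OCc1ccccc1 | intermediate
4 | 5,7-bis(benzyloxy)-4H-chromen-4-one | O=c1ccoc2cc(OCc3ccccc3)cc(OCc3ccccc3)c12 | intermediate
5 | (4-methoxyphenyl)boronic acid | COc1ccc(B(O)O)cc1 | starting material
6 | (2S)-5,7-bis(benzyloxy)-2-(4-methoxyphenyl)chroman-4-one | COc1ccc([C@H]2Oc3cc(OCc4ccccc4)cc(OCc4ccccc4)c3C(=O)C2)cc1 | intermediate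
7 | (2S)-5,7-bis(benzyloxy)-2-(4-methoxyphenyl)-4-(trimethylsilyloxy)-2H-chromene | COc1ccc([C@H]2Oc3cc(OCc4ccccc4)cc(OCc4ccccc4)c3C(O[Si](C)(C)C)=C2)cc1 | intermediate
8 | allyl methyl carbonate | C=CCOC(=O)OC | starting material
9 | (2S,3R)-3-allyl-5,7-bis(benzyloxy)-2-(4-methoxyphenyl)chroman-4-one | COc1ccc([C@H]2Oc3cc(OCc4ccccc4)cc(OCc4ccccc4)c3C(=O)[C@@H]2CC=C)cc1 | intermediate
10 | (2S,3R)-5,7-bis(benzyloxy)-2-(4-methoxyphenyl)-3-(2-oxopropyl)chroman-4-one | COc1ccc([C@H]2Oc3cc(OCc4ccccc4)cc(OCc4ccccc4)c3C(=O)[C@@H]2CC(C)=O)cc1 | intermediate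
11 | (2S,3R)-5,7-bis(benzyloxy)-3-[(3E)-4-(dimethylamino)-2-oxobut-3-en-1-yl]-2-(4-methoxyphenyl)chroman-4-one | COc1ccc([C@H]2Oc3cc(OCc4ccccc4)cc(OCc4ccccc4)c3C(=O)[C@@H]2CC(=O)/C=C/N(C)C)cc1 | intermediate
12 | (2S,3R)-5,7-bis(benzyloxy)-3-[(3Z)-4-hydroxy-2-oxobut-3-en-1-yl]-2-(4-methoxyphenyl)chroman-4-one (enol form of the β-keto aldehyde) | COc1ccc([C@H]2Oc3cc(OCc4ccccc4)cc(OCc4ccccc4)c3C(=O)[C@@H]2CC(=O)/C=C\O)cc1 | intermediate
13 | (2S,3R)-5,7-bis(benzyloxy)-3-[(3E)-4-methoxy-2-oxobut-3-en-1-yl]-2-(4-methoxyphenyl)chroman-4-one | COc1ccc([C@H]2Oc3cc(OCc4ccccc4)cc(OCc4ccccc4)c3C(=O)[C@@H]2CC(=O)/C=C/OC)cc1 | intermediate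
14 | (2S,3R)-5,7-bis(benzyloxy)-3-[(1Z,3E)-2-(tert-butyldimethylsilyloxy)-4-methoxybuta-1,3-dien-1-yl]-2-(4-methoxyphenyl)chroman-4-one | COc1ccc([C@H]2Oc3cc(OCc4ccccc4)cc(OCc4ccccc4)c3C(=O)[C@@H]2/C=C(\O[Si](C)(C)C(C)(C)C)/C=C/OC)cc1 | intermediate
15 | 4-(benzyloxy)benzaldehyde | O=Cc1ccc(OCc2ccccc2)cc1 | starting material
16 | (2S,3R)-5,7-bis(benzyloxy)-3-[(2S,3S)-2-[4-(benzyloxy)phenyl]-4-(tert-butyldimethylsilyloxy)-6-methoxy-3,6-dihydro-2H-pyran-3-yl]-2-(4-methoxyphenyl)chroman-4-one (acetal carbon unassigned) | COc1ccc([C@H]2Oc3cc(OCc4ccccc4)cc(OCc4ccccc4)c3C(=O)[C@@H]2[C@@H]2C(O[Si](C)(C)C(C)(C)C)=CC(OC)O[C@@H]2c2ccc(OCc3ccccc3)cc2)cc1 | intermediate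
17 | (2S,3R)-5,7-bis(benzyloxy)-3-[(2S,3S)-2-[4-(benzyloxy)phenyl]-4-oxo-3,4-dihydro-2H-pyran-3-yl]-2-(4-methoxyphenyl)chroman-4-one | COc1ccc([C@H]2Oc3cc(OCc4ccccc4)cc(OCc4ccccc4)c3C(=O)[C@@H]2[C@@H]2C(=O)C=CO[C@@H]2c2ccc(OCc3ccccc3)cc2)cc1 | intermediate
18 | (2S,3R)-5,7-bis(benzyloxy)-3-[(2S,3S)-2-[4-(benzyloxy)phenyl]-6-chloro-4-oxo-5-(phenylsulfanyl)oxan-3-yl]-2-(4-methoxyphenyl)chroman-4-one (C5 and C6 of the oxane unassigned) | COc1ccc([C@H]2Oc3cc(OCc4ccccc4)cc(OCc4ccccc4)c3C(=O)[C@@H]2[C@@H]2C(=O)C(Sc3ccccc3)C(Cl)O[C@@H]2c2ccc(OCc3ccccc3)cc2)cc1 | intermediate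
19 | (2S,3R)-5,7-bis(benzyloxy)-3-[(2S,3S)-2-[4-(benzyloxy)phenyl]-4-oxo-5-(phenylsulfanyl)-3,4-dihydro-2H-pyran-3-yl]-2-(4-methoxyphenyl)chroman-4-one | COc1ccc([C@H]2Oc3cc(OCc4ccccc4)cc(OCc4ccccc4)c3C(=O)[C@@H]2[C@@H]2C(=O)C(Sc3ccccc3)=CO[C@@H]2c2ccc(OCc3ccccc3)cc2)cc1 | intermediate
20 | (2S,3R)-5,7-bis(benzyloxy)-3-[(2S,3S)-2-[4-(benzyloxy)phenyl]-4-oxo-5-(phenylsulfinyl)-3,4-dihydro-2H-pyran-3-yl]-2-(4-methoxyphenyl)chroman-4-one (sulfur epimers) | COc1ccc([C@H]2Oc3cc(OCc4ccccc4)cc(OCc4ccccc4)c3C(=O)[C@@H]2[C@@H]2C(=O)C(S(=O)c3ccccc3)=CO[C@@H]2c2ccc(OCc3ccccc3)cc2)cc1 | intermediate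
21 | methyl 3-(trimethylsilyloxy)but-2-enoate | COC(=O)C=C(C)O[Si](C)(C)C | starting material
22 | 1-methoxy-1,3-bis(trimethylsilyloxy)buta-1,3-diene | COC(O[Si](C)(C)C)=CC(=C)O[Si](C)(C)C | intermediate
23 | cycloadduct: unit 1 as in 17, joined at C3 to (2''S,3''S)-2''-[4-(benzyloxy)phenyl]-5''-methoxy-4a''-(phenylsulfinyl)-5'',7''-bis(trimethylsilyloxy)-4a'',5'',8'',8a''-tetrahydrochroman-4''-one (C4a'', C5'', C8a'' unassigned) | COc1ccc([C@H]2Oc3cc(OCc4ccccc4)cc(OCc4ccccc4)c3C(=O)[C@@H]2[C@@H]2C(=O)C3(S(=O)c4ccccc4)C(OC)(O[Si](C)(C)C)C=C(O[Si](C)(C)C)CC3O[C@@H]2c2ccc(OCc3ccccc3)cc2)cc1 | intermediate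
24 | dienyl ketal: unit 1 as in 17, joined at C3 to (2''S,3''S)-2''-[4-(benzyloxy)phenyl]-5''-methoxy-5'',7''-bis(trimethylsilyloxy)-5'',8''-dihydrochroman-4''-one | COc1ccc([C@H]2Oc3cc(OCc4ccccc4)cc(OCc4ccccc4)c3C(=O)[C@@H]2[C@@H]2C(=O)C3=C(CC(O[Si](C)(C)C)=CC3(OC)O[Si](C)(C)C)O[C@@H]2c2ccc(OCc3ccccc3)cc2)cc1 | intermediate
25 | (2S,3R)-5,7-bis(benzyloxy)-3-[(2S,3S)-2-[4-(benzyloxy)phenyl]-5,7-dihydroxy-4-oxochroman-3-yl]-2-(4-methoxyphenyl)chroman-4-one | COc1ccc([C@H]2Oc3cc(OCc4ccccc4)cc(OCc4ccccc4)c3C(=O)[C@@H]2[C@@H]2C(=O)c3c(O)cc(O)cc3O[C@@H]2c2ccc(OCc3ccccc3)cc2)cc1 | intermediate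
26 | (2S,3R)-5,7-dihydroxy-3-[(2S,3S)-5,7-dihydroxy-2-(4-hydroxyphenyl)-4-oxochroman-3-yl]-2-(4-methoxyphenyl)chroman-4-one | COc1ccc([C@H]2Oc3cc(O)cc(O)c3C(=O)[C@@H]2[C@@H]2C(=O)c3c(O)cc(O)cc3O[C@@H]2c2ccc(O)cc2)cc1 | target

Total step count: 15.
Longest linear sequence: 14 steps (steps 1 to 12, 14 and 15; step 13 is the one-step preparation of diene 22).

Steps most likely to fail

1. Step 14 (bears the label "Proposed new method:"). The ring oxygen makes C4a''=C8a'' a push–pull alkene, so cycloaddition may be slower than thermolysis of the sulfoxide. Alternatively the diene may add stepwise at C8a'', and ring C of unit 2 may then open by loss of O1''. The fallback sets out from 20 and comes back at 25. It replaces the cycloaddition by three known reaction types: a vinylogous Mukaiyama–Michael addition, a conjugate addition followed by sulfoxide elimination (as practised on 3-sulfinylchromones), and dioxinone thermolysis with 6π-electrocyclisation of the resulting dienylketene (the closing stage of a Danheiser benzannulation). Commercial 2,2,6-trimethyl-4H-1,3-dioxin-4-one is treated with LiN(iPr)2 and Me3SiCl in THF at −78 °C to give the silyl dienol ether [(2,2-dimethyl-6-methylidene-6H-1,3-dioxin-4-yl)oxy]trimethylsilane F1 by γ-deprotonation and O-silylation. With Sc(OTf)3 (10 mol%) in CH2Cl2 at −78 → −20 °C the methylidene carbon of F1 should add to C8a'' of 20, and aqueous work-up should give the α-sulfinyl ketone (2S,3R)-5,7-bis(benzyloxy)-3-[(2S,3S)-2-[4-(benzyloxy)phenyl]-6-[(2,2-dimethyl-4-oxo-4H-1,3-dioxin-6-yl)methyl]-4-oxo-5-(phenylsulfinyl)oxan-3-yl]-2-(4-methoxyphenyl)chroman-4-one F2 as a mixture of epimers at C4a'', C8a'' and sulfur. In this adduct C7'' stays masked inside the dioxinone, so no carbonyl can expel O1''. Warming F2 in toluene at 80 °C should remove benzenesulfenic acid by syn elimination, the epimerisable C4a'' letting the sulfinyl group reach the C8a''-H, and restore the enone as (2S,3R)-5,7-bis(benzyloxy)-3-[(2S,3S)-2-[4-(benzyloxy)phenyl]-6-[(2,2-dimethyl-4-oxo-4H-1,3-dioxin-6-yl)methyl]-4-oxo-3,4-dihydro-2H-pyran-3-yl]-2-(4-methoxyphenyl)chroman-4-one F3 , which is purified. A dilute solution of F3 in dry toluene at 110 °C should lose acetone to give the acylketene (2S,3R)-5,7-bis(benzyloxy)-3-[(2S,3S)-2-[4-(benzyloxy)phenyl]-6-(2,4-dioxobut-3-en-1-yl)-4-oxo-3,4-dihydro-2H-pyran-3-yl]-2-(4-methoxyphenyl)chroman-4-one F4 as a transient species. The C7'' enol of F4 is a dienylketene, which closes the C4a''–C5'' bond by 6π-electrocyclisation and tautomerises to 25 under neutral conditions, with C8a'' remaining sp2 from F3 onwards.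

2. Step 10. Endo or facial selectivity may be lost, either by drift into a stepwise aldol pathway that gives the 2'',3''-trans isomer or by addition to the wrong diene face. The diene may also hydrolyse during a slow reaction with the electron-rich aldehyde. The fallback sets out from 13 (with 15) and comes back at 17. Bu2BOTf and iPr2NEt in CH2Cl2 at −78 °C convert 13 into its Z boron enolate, which should add to 15 to give the syn aldol (2S,3R)-5,7-bis(benzyloxy)-3-[(1S,2S,4E)-1-[4-(benzyloxy)phenyl]-1-hydroxy-5-methoxy-3-oxopent-4-en-2-yl]-2-(4-methoxyphenyl)chroman-4-one F5 through a closed chair transition state. CF3CO2H in CH2Cl2 then converts F5 into 17 by 6-endo addition of the hydroxyl to the β-methoxy enone with loss of methanol, the syn aldol mapping onto the cis product. If the C3 centre does not control the enolate face well enough, the matching antipode of diisopinocampheylboron triflate supplies reagent control.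

3. Step 5. The enolate released on desilylation may live long enough to open ring C of unit 1 by β-elimination of the phenoxide, which erodes the C2 configuration and gives chalcone by-products, or it may be allylated twice or on oxygen. The fallback sets out from 7 and comes back at 10, bypassing 9, and involves no enolate. The acceptor 2-nitropropene F6 is freshly made by dehydrating 2-nitropropan-1-ol over phthalic anhydride and is added to 7 with SnCl4 in CH2Cl2 at −78 °C. The enol silane attacks the nitroalkene terminus on the face opposite the C2 aryl group to give the trimethylsilyl nitronate of (2S,3R)-5,7-bis(benzyloxy)-2-(4-methoxyphenyl)-3-(2-nitropropyl)chroman-4-one F7 as the primary adduct. Aqueous work-up then hydrolyses F7 (Nef reaction) to the 1,4-diketone 10.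

Further compounds
F1 | step 14 | [(2,2-dimethyl-6-methylidene-6H-1,3-dioxin-4-yl)oxy]trimethylsilane | C=C1C=C(O[Si](C)(C)C)OC(C)(C)O1
F2 | step 14 | (2S,3R)-5,7-bis(benzyloxy)-3-[(2S,3S)-2-[4-(benzyloxy)phenyl]-6-[(2,2-dimethyl-4-oxo-4H-1,3-dioxin-6-yl)methyl]-4-oxo-5-(phenylsulfinyl)oxan-3-yl]-2-(4-methoxyphenyl)chroman-4-one | COc1ccc([C@H]2Oc3cc(OCc4ccccc4)cc(OCc4ccccc4)c3C(=O)[C@@H]2[C@@H]2C(=O)C(S(=O)c3ccccc3)C(CC3=CC(=O)OC(C)(C)O3)O[C@@H]2c2ccc(OCc3ccccc3)cc2)cc1
F3 | step 14 | (2S,3R)-5,7-bis(benzyloxy)-3-[(2S,3S)-2-[4-(benzyloxy)phenyl]-6-[(2,2-dimethyl-4-oxo-4H-1,3-dioxin-6-yl)methyl]-4-oxo-3,4-dihydro-2H-pyran-3-yl]-2-(4-methoxyphenyl)chroman-4-one | COc1ccc([C@H]2Oc3cc(OCc4ccccc4)cc(OCc4ccccc4)c3C(=O)[C@@H]2[C@@H]2C(=O)C=C(CC3=CC(=O)OC(C)(C)O3)O[C@@H]2c2ccc(OCc3ccccc3)cc2)cc1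
F4 | step 14 | (2S,3R)-5,7-bis(benzyloxy)-3-[(2S,3S)-2-[4-(benzyloxy)phenyl]-6-(2,4-dioxobut-3-en-1-yl)-4-oxo-3,4-dihydro-2H-pyran-3-yl]-2-(4-methoxyphenyl)chroman-4-one | COc1ccc([C@H]2Oc3cc(OCc4ccccc4)cc(OCc4ccccc4)c3C(=O)[C@@H]2[C@@H]2C(=O)C=C(CC(=O)C=C=O)O[C@@H]2c2ccc(OCc3ccccc3)cc2)cc1
F5 | step 10 | (2S,3R)-5,7-bis(benzyloxy)-3-[(1S,2S,4E)-1-[4-(benzyloxy)phenyl]-1-hydroxy-5-methoxy-3-oxopent-4-en-2-yl]-2-(4-methoxyphenyl)chroman-4-one | COc1ccc([C@H]2Oc3cc(OCc4ccccc4)cc(OCc4ccccc4)c3C(=O)[C@@H]2[C@H](C(=O)/C=C/OC)[C@H](O)c2ccc(OCc3ccccc3)cc2)cc1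
F6 | step 5 | 2-nitropropene | CC(=C)[N+](=O)[O-]
F7 | step 5 | trimethylsilyl nitronate of (2S,3R)-5,7-bis(benzyloxy)-2-(4-methoxyphenyl)-3-(2-nitropropyl)chroman-4-one | COc1ccc([C@H]2Oc3cc(OCc4ccccc4)cc(OCc4ccccc4)c3C(=O)[C@@H]2CC(C)=[N+]([O-])O[Si](C)(C)C)cc1
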